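**Plan**

- Retrosynthesis (germacrane numbering): cut the C8–O angelate; then C6–C7 together with the lactone C12–O (allylchromium/aldehyde ring closure); then C7–C11 and C7=C8 of the side chain (Suzuki coupling, cross-metathesis, C8–O from an epoxide); then C9–C10 (decarboxylative allylation); last C1–C2 and O–C10 of the furanone.
- Forward: the 3(2H)-furanone (ring of O, C3, C2, C1, C10) is made first from methyl ketone 4 (C2–C6, C15) and malonyl chloride 9 (C1, C10, C14, plus an allyl ester that carries C7–C9). The side chain is then grown at C10, the ten-membered carbocycle and the α-methylene-γ-lactone are closed together in step 15, and the angelate goes on last.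
- Enabling feature: the furanone is a cyclic vinylogous ester. O and C2 are the two nucleophilic ends of a C3 methyl-ketone enolate, and C1/C10 are an acyl carbon next to a fully substituted carbon. An ester on C10 therefore activates C10–Cl for O-alkylation and is later expelled as CO2.
- Stereochemistry: C10 from ligand-controlled, enantioconvergent palladium decarboxylative allylation; C8 from a Shi epoxidation; C6 and C7 from the chair-like chromium allylation in the ring closure; the 4Z alkene from butenolide 1; the angelate geometry from angelic anhydride.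

Key step: step 7

Remark: positions are given in germacrane numbering (C1 furanone carbonyl, C2=C3 furanone alkene, C4=C5 Z alkene, C6 and C8 oxygenated carbons, C10 quaternary carbon, C11–C13 methylene lactone, C14/C15 methyls on C10/C4); TBS = tert-butyldimethylsilyl; methyl 2-bromoacrylate, angelic anhydride and the L-fructose-derived Shi ketone are taken as purchasable.

**Route**

Step 1
Reactants: 1 3-methylfuran-2(5H)-one
Product: 2 (2Z)-4-hydroxy-N-methoxy-N,2-dimethylbut-2-enamide
Conditions: MeNH(OMe)·HCl, AlMe3, CH2Cl2, 0 to 25 °C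
Reagents that add atoms: N,O-dimethylhydroxylamine hydrochloride, CNOC.Cl
Why: Aluminium amide aminolysis of the lactone (Weinreb amide formation) breaks only the acyl C–O bond, so the Z alkene of the butenolide ring is carried over as the future C4=C5 geometry.

Step 2
Reactants: 2 (2Z)-4-hydroxy-N-methoxy-N,2-dimethylbut-2-enamide
Product: 3 (2Z)-4-(TBS-oxy)-N-methoxy-N,2-dimethylbut-2-enamide
Conditions: TBSCl, imidazole, DMF, 0 °C
Reagents that add atoms: tert-butyldimethylsilyl chloride, CC(C)(C)[Si](C)(C)Cl
Why: Silyl ether formation at the primary alcohol masks C6–OH and prevents relactonisation.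

Step 3
Reactants: 3 (2Z)-4-(TBS-oxy)-N-methoxy-N,2-dimethylbut-2-enamide
Product: 4 (3Z)-5-(TBS-oxy)-3-methylpent-3-en-2-one
Conditions: MeMgBr, THF, −20 to 0 °C
Reagents that add atoms: methylmagnesium bromide, C[Mg]Br
Why: Weinreb ketone synthesis, in which the chelated tetrahedral intermediate stops at the methyl ketone that supplies C2 and C3.

Step 4
Reactants: 5 2,2,5-trimethyl-1,3-dioxane-4,6-dione
Product: 6 5-chloro-2,2,5-trimethyl-1,3-dioxane-4,6-dione
Conditions: NCS, Et3N (cat.), CH2Cl2, 0 to 25 °C
Reagents that add atoms: N-chlorosuccinimide, O=C1CCC(=O)N1Cl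
Why: Electrophilic α-chlorination of the acidic C5–H of a Meldrum's acid.

Step 5
Reactants: 6 5-chloro-2,2,5-trimethyl-1,3-dioxane-4,6-dione; 7 prop-2-en-1-ol
Product: 8 2-chloro-2-methyl-3-oxo-3-(prop-2-en-1-yloxy)propanoic acid (racemic)
Conditions: MeCN, 70 °C
Reagents that add atoms: none
Why: Alcoholysis of the Meldrum's acid (acyl substitution with loss of acetone) gives the malonic half ester whose allyl group will become C7–C9.

Step 6
Reactants: 8 2-chloro-2-methyl-3-oxo-3-(prop-2-en-1-yloxy)propanoic acid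
Product: 9 prop-2-en-1-yl 2,3-dichloro-2-methyl-3-oxopropanoate (racemic)
Conditions: (COCl)2, DMF (cat.), CH2Cl2, 0 to 25 °C
Reagents that add atoms: oxalyl chloride, O=C(Cl)C(=O)Cl
Why: Acid chloride formation through the chloroiminium intermediate; the α-carbon has no hydrogen, so no ketene can form.

Step 7
Reactants: 4 (3Z)-5-(TBS-oxy)-3-methylpent-3-en-2-one; 9 prop-2-en-1-yl 2,3-dichloro-2-methyl-3-oxopropanoate
Product: 11 prop-2-en-1-yl 5-[(2Z)-4-(TBS-oxy)but-2-en-2-yl]-2-methyl-3-oxo-2,3-dihydrofuran-2-carboxylate (racemic at C10), via chlorodiketone 10 (not isolated)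
Conditions: MgBr2·OEt2, i-Pr2NEt, CH2Cl2, 0 to 25 °C, then 40 °C in the same flask
Reagents that add atoms: none
Why: Proposed new method: soft enolisation of MgBr2-bound 4 at its acetyl methyl group (C2) and C-acylation by the acyl chloride carbon of 9 (C1) give the chelated 1,3-diketonate 10, whose C3 oxygen then displaces the tertiary chloride at C10; the closest known reaction types are the soft-enolisation Claisen acylation of ketones with acid chlorides, the acylation/O-cycloalkylation of active methylene compounds with α-haloacyl chlorides (tetronic acid and interrupted Feist–Bénary-type furanone syntheses) and SN2 displacement at tertiary α-chloro-β-keto esters. The only ring closed is the furanone, by 5-exo-tet O-alkylation; the O···C10···Cl axis can align with the π* orbital of the exocyclic allyl ester carbonyl, so the ester is the activating group that makes substitution at the tertiary centre feasible (bromide from MgBr2 may first exchange for chloride). C10 is the only new stereocentre and is deliberately formed as the racemate, because the allyl ester that activates it is used in step 8 to erase and re-set this centre under ligand control. The step needs C- over O-acylation (secured by the magnesium chelate), enolisation at the acetyl methyl rather than at the γ-positions (kinetic α-deprotonation of the metal-bound ketone), and O-alkylation at C10 rather than lactonisation onto the ester or loss of HCl toward the C10 methyl group (favoured by the five-membered transition state and the weak base).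

Step 8
Reactants: 11 prop-2-en-1-yl 5-[(2Z)-4-(TBS-oxy)but-2-en-2-yl]-2-methyl-3-oxo-2,3-dihydrofuran-2-carboxylate
Product: 12 (2R)-5-[(2Z)-4-(TBS-oxy)but-2-en-2-yl]-2-methyl-2-(prop-2-en-1-yl)furan-3(2H)-one
Conditions: Pd2(dba)3, (R)-t-Bu-PHOX, THF, 25 °C
Reagents that add atoms: none
Why: Decarboxylative asymmetric allylic alkylation (Tsuji–Trost type): zerovalent palladium ionises the allyl ester, the β-keto carboxylate loses CO2 to the achiral 3-furanolate common to both enantiomers of 11, and the ligand-bound allylpalladium alkylates one face of C10, the ligand enantiomer being chosen by analogy with 2-methylcycloalkanone enolates to give 10R.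

Step 9
Reactants: 12 (2R)-5-[(2Z)-4-(TBS-oxy)but-2-en-2-yl]-2-methyl-2-(prop-2-en-1-yl)furan-3(2H)-one; 13 4,4,5,5-tetramethyl-2-vinyl-1,3,2-dioxaborolane
Product: 14 (2R)-5-[(2Z)-4-(TBS-oxy)but-2-en-2-yl]-2-methyl-2-[(2E)-3-(4,4,5,5-tetramethyl-1,3,2-dioxaborolan-2-yl)prop-2-en-1-yl]furan-3(2H)-one
Conditions: second-generation Grubbs catalyst RuCl2(=CHPh)(PCy3)(H2IMes), CH2Cl2, 40 °C
Reagents that add atoms: none
Why: Olefin cross-metathesis engages only the monosubstituted alkene (the trisubstituted and conjugated alkenes are inert) and should give the E-alkenylboronate.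

Step 10
Reactants: 14 the E-alkenylboronate; 15 methyl 2-bromoprop-2-enoate
Product: 16 methyl (3E)-5-{(2R)-5-[(2Z)-4-(TBS-oxy)but-2-en-2-yl]-2-methyl-3-oxo-2,3-dihydrofuran-2-yl}-2-methylidenepent-3-enoate
Conditions: Pd(dppf)Cl2, K3PO4, THF/H2O, 40 °C
Reagents that add atoms: none
Why: Suzuki–Miyaura coupling of the alkenylboronate with the vinylic bromide keeps the E geometry and installs C11–C13 as a 2-(methoxycarbonyl)-1,3-diene.

Step 11
Reactants: 16 the diene ester
Product: 17 methyl 2-[(2S,3S)-3-({(2R)-5-[(2Z)-4-(TBS-oxy)but-2-en-2-yl]-2-methyl-3-oxo-2,3-dihydrofuran-2-yl}methyl)oxiran-2-yl]prop-2-enoate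
Conditions: L-fructose-derived Shi ketone (cat.), Oxone (2KHSO5·KHSO4·K2SO4), K2CO3, n-Bu4NHSO4, MeCN/CH2(OMe)2/aq. Na2B4O7 buffer, 0 °C
Reagents that add atoms: potassium peroxymonosulfate, [K+].[O-]S(=O)(=O)OO
Why: Shi epoxidation (chiral dioxirane, spiro transition state) should attack the trans-disubstituted C7=C8 bond, the most electron-rich alkene present (C11=C13 is an acrylate, C2=C3 a vinylogous ester, C4=C5 the δ-terminus of a dienone with an allylic silyloxy group), and with this ketone enantiomer give the (7S,8S)-epoxide, which sets C8.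

Step 12
Reactants: 17 the vinyl epoxide
Product: 19 methyl (2Z,4S)-2-(bromomethyl)-4-(TBS-oxy)-5-{(2R)-5-[(2Z)-4-(TBS-oxy)but-2-en-2-yl]-2-methyl-3-oxo-2,3-dihydrofuran-2-yl}pent-2-enoate, via bromohydrin 18 (not isolated)
Conditions: MgBr2·OEt2, CH2Cl2, −20 °C; then 2,6-lutidine, TBSOTf, −78 to 0 °C
Reagents that add atoms: magnesium bromide diethyl etherate, [Mg+2].[Br-].[Br-].CCOCC; tert-butyldimethylsilyl trifluoromethanesulfonate, CC(C)(C)[Si](C)(C)OS(=O)(=O)C(F)(F)F
Why: Bromide opens the acrylate-substituted epoxide at the allylic terminus (SN2′ at C13, or SN2 at C7 followed by the usual SN2′ equilibration of secondary Morita–Baylis–Hillman-type bromides) to the conjugated primary allylic bromide with the C8–O bond untouched (retention at C8), and the magnesium alkoxide is silylated before it can cyclise onto the bromide.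

Step 13
Reactants: 19 the bis-silyl ether
Product: 20 methyl (2Z,4S)-2-(bromomethyl)-4-(TBS-oxy)-5-{(2R)-5-[(2Z)-4-hydroxybut-2-en-2-yl]-2-methyl-3-oxo-2,3-dihydrofuran-2-yl}pent-2-enoate
Conditions: CSA (cat.), MeOH/CH2Cl2, 0 °C
Reagents that add atoms: none
Why: Acid-catalysed methanolysis cleaves the unhindered primary allylic silyl ether selectively over the hindered secondary one (steric discrimination) and, having no nucleophilic amine, spares the allylic bromide.

Step 14
Reactants: 20 the primary allylic alcohol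
Product: 21 methyl (2Z,4S)-2-(bromomethyl)-4-(TBS-oxy)-5-{(2R)-2-methyl-3-oxo-5-[(2Z)-4-oxobut-2-en-2-yl]-2,3-dihydrofuran-2-yl}pent-2-enoate
Conditions: Dess–Martin periodinane, NaHCO3, CH2Cl2, 0 °C
Reagents that add atoms: none
Why: Dess–Martin oxidation under buffered, amine-free conditions should give the Z-enal without Z to E isomerisation.

Step 15
Reactants: 21 the bromo aldehyde
Product: 24 tert-butyldimethylsilyl ether of 25 (8-O-TBS macrolactone; same spatial arrangement at C6 C7 C8 C10 as in 27), via allylchromium dichloride 22 (not isolated), via seco hydroxy ester 23 (not isolated)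
Conditions: CrCl2, THF, 25 °C, 21 added slowly (high dilution); then PPTS, CH2Cl2, 25 °C
Reagents that add atoms: none
Why: Intramolecular Nozaki–Hiyama-type (Barbier) allylation: the allylchromium formed by divalent chromium adds through C7 to the aldehyde in a chair-like transition state that should give the anti (6,7-trans) adduct, with the aldehyde approaching C7 anti to the C8–O bond (H8 in the plane of the allyl unit), and the C6 alkoxide then lactonises onto the methyl ester, so that C6 and C7 are set and the ten-membered ring and the α-methylene lactone are closed together.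

Step 16
Reactants: 24 the 8-O-TBS macrolactone
Product: 25 (6R,7R,8S,10R)-8-hydroxy lactone (8-deangeloyl-lychnopholide)
Conditions: HF·pyridine, THF, 0 to 25 °C
Reagents that add atoms: none
Why: Fluoride-mediated desilylation of the secondary silyl ether under non-basic conditions that the α-methylene lactone tolerates.

Step 17
Reactants: 25 the 8-hydroxy lactone; 26 (2Z)-2-methylbut-2-enoic anhydride (angelic anhydride)
Product: 27 lychnopholide
Conditions: DMAP (cat.), Et3N, CH2Cl2, 0 °C
Reagents that add atoms: none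
Why: DMAP-catalysed acylation of the secondary alcohol with the anhydride at low temperature, chosen to limit angelate to tiglate isomerisation; the 5-endo addition of C8–OH to the methylene lactone is geometrically disfavoured.

**Compound list**

1 | 3-methylfuran-2(5H)-one | CC1=CCOC1=O | starting material
2 | (2Z)-4-hydroxy-N-methoxy-N,2-dimethylbut-2-enamide | CON(C)C(=O)/C(C)=C\CO | intermediate
3 | (2Z)-4-(TBS-oxy)-N-methoxy-N,2-dimethylbut-2-enamide | CON(C)C(=O)/C(C)=C\CO[Si](C)(C)C(C)(C)C | intermediate
4 | (3Z)-5-(TBS-oxy)-3-methylpent-3-en-2-one | CC(=O)/C(C)=C\CO[Si](C)(C)C(C)(C)C | intermediate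
5 | 2,2,5-trimethyl-1,3-dioxane-4,6-dione | CC1C(=O)OC(C)(C)OC1=O | starting material
6 | 5-chloro-2,2,5-trimethyl-1,3-dioxane-4,6-dione | CC1(Cl)C(=O)OC(C)(C)OC1=O | intermediate
7 | prop-2-en-1-ol | C=CCO | starting material
8 | 2-chloro-2-methyl-3-oxo-3-(prop-2-en-1-yloxy)propanoic acid (racemic) | C=CCOC(=O)C(C)(Cl)C(=O)O | intermediate
9 | prop-2-en-1-yl 2,3-dichloro-2-methyl-3-oxopropanoate (racemic) | C=CCOC(=O)C(C)(Cl)C(=O)Cl | intermediate
10 | prop-2-en-1-yl (6Z)-8-(TBS-oxy)-2-chloro-2,6-dimethyl-3,5-dioxooct-6-enoate (racemic, not isolated) | C=CCOC(=O)C(C)(Cl)C(=O)CC(=O)/C(C)=C\CO[Si](C)(C)C(C)(C)C | intermediate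
11 | prop-2-en-1-yl 5-[(2Z)-4-(TBS-oxy)but-2-en-2-yl]-2-methyl-3-oxo-2,3-dihydrofuran-2-carboxylate (racemic) | C=CCOC(=O)C1(C)OC(=CC1=O)/C(C)=C\CO[Si](C)(C)C(C)(C)C | intermediate
12 | (2R)-5-[(2Z)-4-(TBS-oxy)but-2-en-2-yl]-2-methyl-2-(prop-2-en-1-yl)furan-3(2H)-one | C=CC[C@@]1(C)OC(=CC1=O)/C(C)=C\CO[Si](C)(C)C(C)(C)C | intermediate
13 | 4,4,5,5-tetramethyl-2-vinyl-1,3,2-dioxaborolane | C=CB1OC(C)(C)C(C)(C)O1 | starting material
14 | (2R)-5-[(2Z)-4-(TBS-oxy)but-2-en-2-yl]-2-methyl-2-[(2E)-3-(pinacolboryl)prop-2-en-1-yl]furan-3(2H)-one | CC1(C)OB(/C=C/C[C@@]2(C)OC(=CC2=O)/C(C)=C\CO[Si](C)(C)C(C)(C)C)OC1(C)C | intermediate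
15 | methyl 2-bromoprop-2-enoate | C=C(Br)C(=O)OC | starting material
16 | methyl (3E)-5-{(2R)-5-[(2Z)-4-(TBS-oxy)but-2-en-2-yl]-2-methyl-3-oxo-2,3-dihydrofuran-2-yl}-2-methylidenepent-3-enoate | C=C(C(=O)OC)/C=C/C[C@@]1(C)OC(=CC1=O)/C(C)=C\CO[Si](C)(C)C(C)(C)C | intermediate
17 | methyl 2-[(2S,3S)-3-({(2R)-5-[(2Z)-4-(TBS-oxy)but-2-en-2-yl]-2-methyl-3-oxo-2,3-dihydrofuran-2-yl}methyl)oxiran-2-yl]prop-2-enoate | C=C(C(=O)OC)[C@@H]1O[C@H]1C[C@@]2(C)OC(=CC2=O)/C(C)=C\CO[Si](C)(C)C(C)(C)C | intermediate
18 | methyl (2Z,4S)-2-(bromomethyl)-4-hydroxy-5-{(2R)-5-[(2Z)-4-(TBS-oxy)but-2-en-2-yl]-2-methyl-3-oxo-2,3-dihydrofuran-2-yl}pent-2-enoate (not isolated) | COC(=O)/C(CBr)=C/[C@@H](O)C[C@@]1(C)OC(=CC1=O)/C(C)=C\CO[Si](C)(C)C(C)(C)C | intermediate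
19 | 4-O-TBS ether of 18 | COC(=O)/C(CBr)=C/[C@@H](O[Si](C)(C)C(C)(C)C)C[C@@]1(C)OC(=CC1=O)/C(C)=C\CO[Si](C)(C)C(C)(C)C | intermediate
20 | primary allylic alcohol from 19 (C6–OH free, C8–OTBS) | COC(=O)/C(CBr)=C/[C@@H](O[Si](C)(C)C(C)(C)C)C[C@@]1(C)OC(=CC1=O)/C(C)=C\CO | intermediate
21 | Z-enal from 20 (C6 aldehyde, C13 bromide, C8–OTBS) | COC(=O)/C(CBr)=C/[C@@H](O[Si](C)(C)C(C)(C)C)C[C@@]1(C)OC(=CC1=O)/C(C)=C\C=O | intermediate
22 | allylchromium dichloride from 21 (trivalent chromium on C13, not isolated) | COC(=O)/C(C[Cr](Cl)Cl)=C/[C@@H](O[Si](C)(C)C(C)(C)C)C[C@@]1(C)OC(=CC1=O)/C(C)=C\C=O | intermediate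
23 | seco hydroxy ester (ten-membered ring closed, C6–OH, methyl ester at C12, not isolated) | C=C(C(=O)OC)[C@@H]1[C@@H](O[Si](C)(C)C(C)(C)C)C[C@@]2(C)OC(=CC2=O)/C(C)=C\[C@H]1O | intermediate
24 | tert-butyldimethylsilyl ether of 25 (8-O-TBS macrolactone) | C=C1C(=O)O[C@@H]2/C=C(/C)C3=CC(=O)[C@@](C)(C[C@H](O[Si](C)(C)C(C)(C)C)[C@@H]12)O3 | intermediate
25 | (6R,7R,8S,10R)-8-hydroxy lactone (8-deangeloyl-lychnopholide) | C=C1C(=O)O[C@@H]2/C=C(/C)C3=CC(=O)[C@@](C)(C[C@H](O)[C@@H]12)O3 | intermediate
26 | (2Z)-2-methylbut-2-enoic anhydride (angelic anhydride) | C/C=C(/C)C(=O)OC(=O)/C(C)=C\C | starting material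
27 | lychnopholide, (6R,7R,8S,10R) | C=C1C(=O)O[C@@H]2/C=C(/C)C3=CC(=O)[C@@](C)(C[C@H](OC(=O)/C(C)=C\C)[C@@H]12)O3 | target

**Summary**

Total step count: 17. Longest linear sequence: 14 steps (steps 1–3 and 7–17, from 3-methylfuran-2(5H)-one); steps 4–6 form the side branch to 9.

Steps most likely to fail:

1. Step 7 (Proposed new method). The annulation may be diverted by O-acylation, by lactonisation of the diketonate onto the allyl ester, by loss of HCl toward the C10 methyl group, or by halogen transfer instead of ring closure. Fallback with known reaction types, setting out from 4: soft-enolisation C-acylation with 2-bromopropanoyl chloride (MgBr2·OEt2, i-Pr2NEt) gives the bromodiketone F1. K2CO3 in acetone closes it by O-alkylation at the secondary bromide to the 2-methylfuranone F2. NaHMDS and allyl chloroformate then give the allyl enol carbonate F3, which under the palladium conditions of step 8 (decarboxylative allylation of an allyl enol carbonate) gives 12, where the route is rejoined.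

2. Step 8. The aromatic furanolate may give low enantioselectivity or the opposite sense of induction, or be allylated at oxygen or at C2. Fallback, setting out from 11: Pd(PPh3)4 in THF gives the racemic allyl furanone F4, which is resolved by preparative chromatography on a chiral stationary phase to return 12.

3. Step 15. The ring closure may suffer from oligomerisation, from loss of the C8 silyloxy group by 1,4-elimination from the allylchromium, from Z to E isomerisation of the enal, or from poor facial selectivity. Fallback, setting out from 19: hexamethyldisilane and Pd(PPh3)4 convert the allylic bromide into the allylsilane F5. CSA in methanol frees the primary alcohol F6, and Dess–Martin periodinane gives the aldehyde F7. TiCl4 in CH2Cl2 at −78 °C under high dilution then closes the ring by an intramolecular Hosomi–Sakurai allylation through an open transition state, and lactonisation of the resulting hydroxy ester 23 returns 24.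

Further compounds
F1 | step 7 | (6Z)-2-bromo-8-(TBS-oxy)-6-methyloct-6-ene-3,5-dione (racemic) | CC(Br)C(=O)CC(=O)/C(C)=C\CO[Si](C)(C)C(C)(C)C
F2 | step 7 | 5-[(2Z)-4-(TBS-oxy)but-2-en-2-yl]-2-methylfuran-3(2H)-one (racemic) | CC1OC(=CC1=O)/C(C)=C\CO[Si](C)(C)C(C)(C)C
F3 | step 7 | 5-[(2Z)-4-(TBS-oxy)but-2-en-2-yl]-2-methylfuran-3-yl prop-2-en-1-yl carbonate | C=CCOC(=O)Oc1cc(/C(C)=C\CO[Si](C)(C)C(C)(C)C)oc1C
F4 | step 8 | racemic 5-[(2Z)-4-(TBS-oxy)but-2-en-2-yl]-2-methyl-2-(prop-2-en-1-yl)furan-3(2H)-one | C=CCC1(C)OC(=CC1=O)/C(C)=C\CO[Si](C)(C)C(C)(C)C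
F5 | step 15 | allylsilane from 19 (C13–SiMe3 in place of C13–Br) | COC(=O)/C(C[Si](C)(C)C)=C/[C@@H](O[Si](C)(C)C(C)(C)C)C[C@@]1(C)OC(=CC1=O)/C(C)=C\CO[Si](C)(C)C(C)(C)C
F6 | step 15 | primary allylic alcohol from F5 | COC(=O)/C(C[Si](C)(C)C)=C/[C@@H](O[Si](C)(C)C(C)(C)C)C[C@@]1(C)OC(=CC1=O)/C(C)=C\CO
F7 | step 15 | Z-enal from F6 | COC(=O)/C(C[Si](C)(C)C)=C/[C@@H](O[Si](C)(C)C(C)(C)C)C[C@@]1(C)OC(=CC1=O)/C(C)=C\C=O
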